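Ring A of the flavone is grown last onto a preformed 2-aryl-4-pyranone (ring C), so the C4a–C5 bond is the final skeletal bond. On heating, a racemic 4-(6-aryl-4-oxopyran-2-yl)-2,3-dimethoxycyclobutenone should open to a dienylketene whose ketene carbon closes onto pyranone C3. Enolisation then gives ring A with the C5 hydroxyl, the C6 and C7 methoxy groups (from dimethyl squarate) and C8–H (the cyclobutenone C4–H) in place. The precursor is assembled by two zincation/cross-coupling events on 4H-pyran-4-one: first with a benzyl-protected ring B bromide, then with 4-chloro-2,3-dimethoxycyclobutenone. Hydrogenolysis of the benzyl ether ends the synthesis.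

Key step: step 9

Remark on the chemistry: every compound that carries the cyclobutenone C4 stereocentre, and the transient ring-fused dienone, is racemic. That centre is flattened in the key step and the target is achiral, so no stereocontrol is needed. The 4-chlorocyclobutenone is a vinylogous α-chloro ether and is assumed to be usable only as a freshly made solution.

Step 1
Reactants: 1 1,2,4-trimethoxybenzene
Product: 3 2,3,6-trimethoxybenzaldehyde, via aryllithium 2 (not isolated)
Conditions: n-BuLi, THF, 0 °C to rt; DMF, −78 °C to rt; H2O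
Reagents that add atoms: N,N-dimethylformamide CN(C)C=O
Why: Directed ortho-metalation removes the proton flanked by two methoxy groups (C3–H of 1, the preferred site), and the aryllithium is formylated by DMF.

Step 2
Reactants: 3 2,3,6-trimethoxybenzaldehyde
Product: 4 3-bromo-2,5,6-trimethoxybenzaldehyde
Conditions: NBS, MeCN, rt
Reagents that add atoms: N-bromosuccinimide O=C1CCC(=O)N1Br
Why: Electrophilic aromatic bromination should take the free position that is para to one methoxy group, ortho to another and only meta to the formyl group, because the other free position is para to the deactivating formyl group.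

Step 3
Reactants: 4 3-bromo-2,5,6-trimethoxybenzaldehyde
Product: 6 3-bromo-2,5,6-trimethoxyphenol, via aryl formate 5 (not isolated)
Conditions: mCPBA, CH2Cl2, rt; then K2CO3 (cat.), MeOH, rt
Reagents that add atoms: meta-chloroperbenzoic acid OOC(=O)c1cccc(Cl)c1
Why: Baeyer–Villiger oxidation of an electron-rich 2,6-dialkoxybenzaldehyde proceeds by aryl migration to the formate, which catalytic methoxide removes to leave the phenol between the two methoxy groups.

Step 4
Reactants: 6 3-bromo-2,5,6-trimethoxyphenol
Product: 7 3-(benzyloxy)-1-bromo-2,4,5-trimethoxybenzene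
Conditions: BnBr, K2CO3, DMF, rt
Reagents that add atoms: benzyl bromide BrCc1ccccc1
Why: Williamson ether synthesis on the phenoxide; benzyl is chosen because it tolerates zinc amides, zerovalent palladium and 110 °C and leaves by hydrogenolysis without touching the methyl ethers.

Step 5
Reactants: 8 4H-pyran-4-one; 7 3-(benzyloxy)-1-bromo-2,4,5-trimethoxybenzene
Product: 10 2-[3-(benzyloxy)-2,4,5-trimethoxyphenyl]-4H-pyran-4-one, via dipyranonylzinc 9 (not isolated)
Conditions: TMP2Zn·2MgCl2·2LiCl, THF, −30 to 0 °C; then 7, Pd(OAc)2, SPhos, THF, 50 °C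
Reagents that add atoms: none
Why: Deprotonative zincation of the pyranone C–H next to ring oxygen, as established for chromone C2 (MgCl2 on the carbonyl oxygen keeps the amide away from C3), gives a heteroarylzinc that resists ring opening and undergoes Negishi coupling with the aryl bromide.

Step 6
Reactants: 11 dimethyl squarate (3,4-dimethoxycyclobut-3-ene-1,2-dione)
Product: 12 racemic 4-hydroxy-2,3-dimethoxycyclobut-2-en-1-one
Conditions: LiAlH(OtBu)3, THF, −78 to −40 °C; cold H2O work-up
Reagents that add atoms: none
Why: Carbonyl reduction: one bulky hydride adds 1,2 to one of the two equivalent squarate carbonyl groups, and the resulting alkoxide of a vinylogous ester is not reduced further at low temperature.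

Step 7
Reactants: 12 racemic 4-hydroxy-2,3-dimethoxycyclobut-2-en-1-one
Product: 13 racemic 4-chloro-2,3-dimethoxycyclobut-2-en-1-one
Conditions: PPh3, NCS, CH2Cl2, −20 to 0 °C; used at once as a solution
Reagents that add atoms: N-chlorosuccinimide O=C1CCC(=O)N1Cl
Why: Appel-type chlorination converts the activated secondary alcohol into the chloride without free acid (which would hydrolyse the enol ether), and chloride should end at C4 because that isomer keeps the vinylogous ester conjugation.

Step 8
Reactants: 10 2-[3-(benzyloxy)-2,4,5-trimethoxyphenyl]-4H-pyran-4-one; 13 racemic 4-chloro-2,3-dimethoxycyclobut-2-en-1-one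
Product: 15 racemic 4-{6-[3-(benzyloxy)-2,4,5-trimethoxyphenyl]-4-oxo-4H-pyran-2-yl}-2,3-dimethoxycyclobut-2-en-1-one, via diorganozinc 14 (not isolated)
Conditions: TMP2Zn·2MgCl2·2LiCl, THF, −30 to 0 °C; then 13, Pd(dba)2, P(2-furyl)3, THF, 0 to 25 °C
Reagents that add atoms: none
Why: The only pyranone C–H next to ring oxygen (C6) is zincated as in step 5, and zerovalent palladium inserts into the allylic, carbonyl-activated C4–Cl bond of 13 so that Negishi transmetalation and reductive elimination join C4 to the pyranone, the zinc counterpart of the established palladium coupling of 4-chlorocyclobutenones with aryl- and vinylstannanes, run at 25 °C so that the four-membered ring should stay closed.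

Step 9
Reactants: 15 racemic 4-{6-[3-(benzyloxy)-2,4,5-trimethoxyphenyl]-4-oxo-4H-pyran-2-yl}-2,3-dimethoxycyclobut-2-en-1-one
Product: 18 3'-benzyloxy-5-hydroxy-6,7,2',4',5'-pentamethoxyflavone, via dienylketene 16 (not isolated), via cyclohexadienone 17 (not isolated)
Conditions: toluene (0.02 M), 110 °C, argon
Reagents that add atoms: none
Why: Heating cleaves the cyclobutenone C1–C4 bond by conrotatory 4π-electrocyclic opening to dienylketene 16; thermal disrotatory 6π-electrocyclisation then joins the electrophilic ketene carbon to pyranone C3 (the nucleophilic α-carbon of the vinylogous ester), closing ring A through the new C4a–C5 bond to give cyclohexadienone 17, whose doubly activated C4a–H shifts to oxygen to give the chelated 5-hydroxyl. The closest known reaction type is the thermal benzannulation of 4-aryl and 4-heteroaryl cyclobutenones to fused phenols (Danheiser benzannulation, Moore cyclisation). Ring A is the only ring closed and it closes by 6π-electrocyclisation; no stereocentre survives, since C4 of 15 becomes the sp2 carbon C8 and the transient C4a centre of 17 is erased on tautomerisation. The selectivity needed is regiochemical and geometric: of the two neighbours of the future C8a, only C3 offers a π bond (the other is the ring oxygen), so C5–OH, C6–OMe, C7–OMe and C8–H are fixed by the substitution of the four-membered ring. Outward rotation of the pyranone gives a ketene isomer that cannot cyclise, but it should revert to 15 and drain through the inward-rotated isomer 16. High dilution in a non-nucleophilic solvent should keep the ketene from dimerising or being trapped.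

Step 10
Reactants: 18 3'-benzyloxy-5-hydroxy-6,7,2',4',5'-pentamethoxyflavone
Product: 19 psiadiarabicin (5,3'-dihydroxy-6,7,2',4',5'-pentamethoxyflavone)
Conditions: H2 (1 atm), Pd/C, EtOAc–MeOH, rt
Reagents that add atoms: none
Why: Catalytic hydrogenolysis cleaves the benzylic C–O bond selectively, since the vinylogous-ester C2=C3 bond of the flavone is reduced much more slowly, so the reaction is stopped after one equivalent of hydrogen.

Compound list
1 | 1,2,4-trimethoxybenzene | COc1ccc(OC)c(OC)c1 | starting material
2 | (2,3,6-trimethoxyphenyl)lithium | [Li]c1c(OC)ccc(OC)c1OC | intermediate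
3 | 2,3,6-trimethoxybenzaldehyde | O=Cc1c(OC)ccc(OC)c1OC | intermediate
4 | 3-bromo-2,5,6-trimethoxybenzaldehyde | O=Cc1c(OC)c(Br)cc(OC)c1OC | intermediate
5 | 3-bromo-2,5,6-trimethoxyphenyl formate | O=COc1c(OC)c(Br)cc(OC)c1OC | intermediate
6 | 3-bromo-2,5,6-trimethoxyphenol | Oc1c(OC)c(Br)cc(OC)c1OC | intermediate
7 | 3-(benzyloxy)-1-bromo-2,4,5-trimethoxybenzene | COc1cc(Br)c(OC)c(OCc2ccccc2)c1OC | intermediate
8 | 4H-pyran-4-one | O=c1ccocc1 | starting material
9 | bis(4-oxo-4H-pyran-2-yl)zinc (as its MgCl2/LiCl complex) | O=c1ccoc([Zn]c2cc(=O)cco2)c1 | intermediate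
10 | 2-[3-(benzyloxy)-2,4,5-trimethoxyphenyl]-4H-pyran-4-one | COc1cc(-c2cc(=O)cco2)c(OC)c(OCc2ccccc2)c1OC | intermediate
11 | dimethyl squarate (3,4-dimethoxycyclobut-3-ene-1,2-dione) | COc1c(OC)c(=O)c1=O | starting material
12 | racemic 4-hydroxy-2,3-dimethoxycyclobut-2-en-1-one | COC1=C(OC)C(O)C1=O | intermediate
13 | racemic 4-chloro-2,3-dimethoxycyclobut-2-en-1-one | COC1=C(OC)C(Cl)C1=O | intermediate
14 | bis{6-[3-(benzyloxy)-2,4,5-trimethoxyphenyl]-4-oxo-4H-pyran-2-yl}zinc (as its MgCl2/LiCl complex) | COc1cc(-c2cc(=O)cc([Zn]c3cc(=O)cc(-c4cc(OC)c(OC)c(OCc5ccccc5)c4OC)o3)o2)c(OC)c(OCc2ccccc2)c1OC | intermediate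
15 | racemic 4-{6-[3-(benzyloxy)-2,4,5-trimethoxyphenyl]-4-oxo-4H-pyran-2-yl}-2,3-dimethoxycyclobut-2-en-1-one | COC1=C(OC)C(c2cc(=O)cc(-c3cc(OC)c(OC)c(OCc4ccccc4)c3OC)o2)C1=O | intermediate
16 | (3E)-4-{6-[3-(benzyloxy)-2,4,5-trimethoxyphenyl]-4-oxo-4H-pyran-2-yl}-2,3-dimethoxybuta-1,3-dien-1-one (dienylketene, pyranone cis to the ketene carbon chain) | O=C=C(OC)/C(OC)=C\c1cc(=O)cc(-c2cc(OC)c(OC)c(OCc3ccccc3)c2OC)o1 | intermediate
17 | racemic 2-[3-(benzyloxy)-2,4,5-trimethoxyphenyl]-6,7-dimethoxy-4aH-chromene-4,5-dione | COC1=C(OC)C(=O)C2C(=O)C=C(c3cc(OC)c(OC)c(OCc4ccccc4)c3OC)OC2=C1 | intermediate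
18 | 3'-benzyloxy-5-hydroxy-6,7,2',4',5'-pentamethoxyflavone | COc1cc2oc(-c3cc(OC)c(OC)c(OCc4ccccc4)c3OC)cc(=O)c2c(O)c1OC | intermediate
19 | psiadiarabicin (5,3'-dihydroxy-6,7,2',4',5'-pentamethoxyflavone) | COc1cc(-c2cc(=O)c3c(O)c(OC)c(OC)cc3o2)c(OC)c(O)c1OC | target

Total step count: 10. Longest linear sequence: 8 steps (steps 1–5 and 8–10, from 1,2,4-trimethoxybenzene); the squarate branch (steps 6 and 7) joins at step 8.

Steps most likely to fail

Step 9 (key step). At the temperature needed for ring opening, the ketene may be consumed by dimerisation or by trapping with adventitious nucleophiles before it passes through the disfavoured inward-rotated geometry and closes. Fallback, a classical flavone construction that sets out from 7 and comes back at 19: bromine–lithium exchange on 7 (n-BuLi, THF, −78 °C) and formylation with DMF should give 3-(benzyloxy)-2,4,5-trimethoxybenzaldehyde F1. Claisen–Schmidt condensation of F1 with commercial 1-(2-hydroxy-4,5,6-trimethoxyphenyl)ethanone (CC(=O)c1c(O)cc(OC)c(OC)c1OC; KOH, EtOH, rt) should give (E)-3-[3-(benzyloxy)-2,4,5-trimethoxyphenyl]-1-(2-hydroxy-4,5,6-trimethoxyphenyl)prop-2-en-1-one F2. Oxidative cyclisation (I2 cat., DMSO, 120 °C) should give 3'-benzyloxy-5,6,7,2',4',5'-hexamethoxyflavone F3. BCl3 (CH2Cl2, −78 to 0 °C) should then cleave the benzyl ether and, through chelation to the C4 carbonyl, only the peri C5 methyl ether, arriving at 19.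

Step 8. The labile chloride may ionise or hydrolyse faster than zerovalent palladium inserts. Transmetalation from zinc may be slow enough for homocoupling to take over. Reductive elimination may also occur at the transposed allylic terminus (C2 of the four-membered ring). Fallback, the organotin variant of the coupling, which sets out from 10 and comes back at 15: zinc reagent 14, made as in step 8, is quenched with I2 (THF, 0 °C) to give 2-[3-(benzyloxy)-2,4,5-trimethoxyphenyl]-6-iodo-4H-pyran-4-one F4. Stannylation with Me3SnSnMe3 (Pd(PPh3)4, toluene, 90 °C) should give 2-[3-(benzyloxy)-2,4,5-trimethoxyphenyl]-6-(trimethylstannyl)-4H-pyran-4-one F5. Stille coupling of F5 with 13 (PdCl2(PhCN)2, P(2-furyl)3, dioxane, 25 °C) is the established way to arylate 4-chlorocyclobutenones and should return 15.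

Step 7. As a vinylogous α-chloro ether, the product may ionise during formation or handling, leading to hydrolysis of the enol ether (loss of methanol to the cyclobutenedione) or to allylic transposition of chloride. Fallback, which replaces the chloride by a storable allylic carbonate, sets out from 12 and comes back at 15: acylation of 12 with methyl chloroformate (pyridine, CH2Cl2, 0 °C) should give racemic methyl 2,3-dimethoxy-4-oxocyclobut-2-en-1-yl carbonate F6. Its ionisation by zerovalent palladium (Pd(dba)2, P(2-furyl)3, THF, 25 °C) with loss of CO2, followed by arylation with zinc reagent 14 (palladium-catalysed allylic substitution with an organozinc), should give 15.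

Further compounds
F1 | step 9 | 3-(benzyloxy)-2,4,5-trimethoxybenzaldehyde | COc1cc(C=O)c(OC)c(OCc2ccccc2)c1OC
F2 | step 9 | (E)-3-[3-(benzyloxy)-2,4,5-trimethoxyphenyl]-1-(2-hydroxy-4,5,6-trimethoxyphenyl)prop-2-en-1-one | COc1cc(O)c(C(=O)/C=C/c2cc(OC)c(OC)c(OCc3ccccc3)c2OC)c(OC)c1OC
F3 | step 9 | 3'-benzyloxy-5,6,7,2',4',5'-hexamethoxyflavone | COc1cc2oc(-c3cc(OC)c(OC)c(OCc4ccccc4)c3OC)cc(=O)c2c(OC)c1OC
F4 | step 8 | 2-[3-(benzyloxy)-2,4,5-trimethoxyphenyl]-6-iodo-4H-pyran-4-one | COc1cc(-c2cc(=O)cc(I)o2)c(OC)c(OCc2ccccc2)c1OC
F5 | step 8 | 2-[3-(benzyloxy)-2,4,5-trimethoxyphenyl]-6-(trimethylstannyl)-4H-pyran-4-one | COc1cc(-c2cc(=O)cc([Sn](C)(C)C)o2)c(OC)c(OCc2ccccc2)c1OC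
F6 | step 7 | racemic methyl 2,3-dimethoxy-4-oxocyclobut-2-en-1-yl carbonate | COC(=O)OC1C(OC)=C(OC)C1=O
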